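**Retrosynthetic overview**

1. Numbering used below: ring A is the trimethoxybenzene (C1–C4, C4a, C9a), ring C the seven-membered ring (C5 carbinol, C6 and C7 methyl-bearing, C8 methylene, C9 spiro), ring B the 2,6-dimethoxycyclohexadienone. The last C–C bond is C9–C9a, made by phenolic para–ortho′ oxidative coupling of a 1,4-diarylbutane; this closes ring C and turns ring B into the dienone (C9 is not stereogenic because ring B is symmetric).
2. Key disconnections are C7–C8 and C4a–C5. The enabling feature is that the oxygen on C5 and the methyl-bearing C7 of ring C are 1,3-related, so C5–C6–C7 with both methyl groups is a cis-3,4-dimethyl-β-lactone (C5 = acyl carbon, C7 = alkyl–oxygen carbon). It is flanked by two natural carbanion sites: C8 (benzylic to ring B before dearomatisation) and C4a of ring A.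
3. In one flask a benzylic Grignard reagent opens the lactone at C7 with inversion, and an aryllithium then acylates itself on the resulting carboxylate. This gives the full carbon chain with C6 and C7 set.
4. C6 and C7 come from one catalytic asymmetric ketene–aldehyde cycloaddition; C5 is set by Corey–Bakshi–Shibata reduction of the aryl ketone.
5. Ring order: temporary oxetanone (made, then opened); rings A and B bought as arenes; ring C and the dienone of ring B formed together in the penultimate step.

Key step: step 4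

Assumption: O-trimethylsilylquinidine is taken to give the (3S,4R)-lactone in step 1; if the sense of induction were opposite, the pseudoenantiomeric O-trimethylsilylquinine would be used with no other change.

**Step 1**
Reactants: 1 propionyl chloride; 2 acetaldehyde
Product: 4 (3S,4R)-3,4-dimethyloxetan-2-one, via methylketene 3 (not isolated)
Conditions: O-trimethylsilylquinidine (10 mol%), LiClO4, iPr2NEt, CH2Cl2/Et2O, −78 °C
Reagents that add atoms: none
Why: Catalytic asymmetric acyl halide–aldehyde cyclocondensation (formal ketene–aldehyde [2+2] cycloaddition): the alkaloid-bound ammonium enolate of methylketene 3 should add to the LiClO4-activated aldehyde through a closed transition state that gives the cis-lactone, the alkaloid setting the absolute configuration at C3 and C4 together.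

**Step 2**
Reactants: 5 4-(benzyloxy)-3,5-dimethoxybenzaldehyde
Product: 6 [4-(benzyloxy)-3,5-dimethoxyphenyl]methanol
Conditions: NaBH4, MeOH, 0 °C
Reagents that add atoms: none
Why: Borohydride reduction of an aromatic aldehyde; the benzyl ether and methoxy groups are inert.

**Step 3**
Reactants: 6 [4-(benzyloxy)-3,5-dimethoxyphenyl]methanol
Product: 7 2-(benzyloxy)-5-(chloromethyl)-1,3-dimethoxybenzene
Conditions: SOCl2, CH2Cl2, 0 °C
Reagents that add atoms: thionyl chloride, O=S(Cl)Cl
Why: Chlorodehydroxylation of an electron-rich benzylic alcohol through its chlorosulfite (Darzens-type chlorination); no stereocenter is involved.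

**Step 4**
Reactants: 7 2-(benzyloxy)-5-(chloromethyl)-1,3-dimethoxybenzene; 4 (3S,4R)-3,4-dimethyloxetan-2-one; 8 5-bromo-1,2,3-trimethoxybenzene
Product: 13 (2S,3R)-4-[4-(benzyloxy)-3,5-dimethoxyphenyl]-2,3-dimethyl-1-(3,4,5-trimethoxyphenyl)butan-1-one, via benzylmagnesium chloride 9 (not isolated), via chloromagnesium carboxylate 10 (not isolated), via aryllithium 11 (not isolated), via ketone gem-diolate 12 (not isolated)
Conditions: 7, Mg turnings, THF, 0 °C; then 4, CuBr·SMe2 (10 mol%), THF/Me2S, −45 °C; then 11 (from 8, n-BuLi, THF, −78 °C, 2.5 equiv), −78 → 0 °C; inverse quench into cold 1 M HCl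
Reagents that add atoms: none
Why: The benzylic Grignard reagent 9, turned over through a benzylcopper species by catalytic CuBr·SMe2, attacks the alkyl–oxygen carbon C4 of the strained lactone in an SN2 sense and so forms the C7–C8 bond while releasing carboxylate 10; aryllithium 11 then adds once to the carboxylate carbon to form the C4a–C5 bond as gem-diolate 12, which gives the ketone only on acidic quench. The closest known reaction types are the copper-catalysed Grignard opening of β-lactones to β-branched carboxylic acids and the organolithium–carboxylate ketone synthesis, here run in one flask. No ring is closed: the temporary four-membered ring is opened and its strain drives the first bond. C7 is set by stereospecific inversion at lactone C4 and C6 is carried over unchanged from lactone C3, so the cis-lactone should give the syn-dimethyl pattern. The step needs alkyl–oxygen rather than acyl–oxygen cleavage and substitution rather than elimination, which the soft copper nucleophile at low temperature and the ring strain should secure, and it needs mono-addition without epimerisation at C6, which the dianionic tetrahedral intermediate 12 should secure because no ketone exists until the quench.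

**Step 5**
Reactants: 13 (2S,3R)-4-[4-(benzyloxy)-3,5-dimethoxyphenyl]-2,3-dimethyl-1-(3,4,5-trimethoxyphenyl)butan-1-one
Product: 14 (1R,2S,3R)-4-[4-(benzyloxy)-3,5-dimethoxyphenyl]-2,3-dimethyl-1-(3,4,5-trimethoxyphenyl)butan-1-ol
Conditions: 2-methyl-CBS-oxazaborolidine (50 mol%, enantiomer chosen for the (1R)-carbinol), BH3·SMe2, THF, −20 °C
Reagents that add atoms: none
Why: Corey–Bakshi–Shibata reduction: the aryl group acts as the large ketone substituent, and the chosen enantiomer of the oxazaborolidine–borane complex should deliver hydride to the face that gives the (1R)-carbinol (syn to the C2 methyl); catalyst control is needed because the Felkin–Anh preference of the ketone favours the epimer.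

**Step 6**
Reactants: 14 (1R,2S,3R)-4-[4-(benzyloxy)-3,5-dimethoxyphenyl]-2,3-dimethyl-1-(3,4,5-trimethoxyphenyl)butan-1-ol
Product: 15 {[(1R,2S,3R)-4-[4-(benzyloxy)-3,5-dimethoxyphenyl]-2,3-dimethyl-1-(3,4,5-trimethoxyphenyl)butyl]oxy}(tert-butyl)dimethylsilane
Conditions: TBSOTf, 2,6-lutidine, CH2Cl2, −78 → 0 °C
Reagents that add atoms: tert-butyldimethylsilyl trifluoromethanesulfonate (TBSOTf), CC(C)(C)[Si](C)(C)OS(=O)(=O)C(F)(F)F
Why: Silylation of a hindered secondary benzylic alcohol with a silyl triflate and a non-nucleophilic base; it masks the hydroxyl that would otherwise trap the phenoxenium ion of step 8 as a spiro ether.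

**Step 7**
Reactants: 15 {[(1R,2S,3R)-4-[4-(benzyloxy)-3,5-dimethoxyphenyl]-2,3-dimethyl-1-(3,4,5-trimethoxyphenyl)butyl]oxy}(tert-butyl)dimethylsilane
Product: 16 4-[(2R,3S,4R)-4-{[tert-butyl(dimethyl)silyl]oxy}-2,3-dimethyl-4-(3,4,5-trimethoxyphenyl)butyl]-2,6-dimethoxyphenol
Conditions: H2 (1 atm), Pd/C (10 wt% palladium on carbon), EtOAc, rt
Reagents that add atoms: none
Why: Hydrogenolysis of the aryl benzyl ether over palladium; the benzylic silyl ether and the alkoxyarenes are expected to survive under neutral conditions in ethyl acetate.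

**Step 8**
Reactants: 16 4-[(2R,3S,4R)-4-{[tert-butyl(dimethyl)silyl]oxy}-2,3-dimethyl-4-(3,4,5-trimethoxyphenyl)butyl]-2,6-dimethoxyphenol
Product: 17 (5R,6S,7R)-5-{[tert-butyl(dimethyl)silyl]oxy}-1,2,3,3′,5′-pentamethoxy-6,7-dimethyl-5,6,7,8-tetrahydrospiro[benzo[7]annulene-9,1′-cyclohexa-2′,5′-dien]-4′-one
Conditions: PhI(OCOCF3)2, CF3CH2OH, −40 °C
Reagents that add atoms: none
Why: Phenolic oxidative para–ortho′ coupling with a trivalent iodine oxidant in a fluoroalcohol (dearomatising spirocyclisation): the phenoxenium ion of ring B should be attacked at its para carbon by the ring-A carbon ortho to the side chain (ortho to one methoxy group and para to another, both such positions equivalent), the two methoxy groups of ring B block ortho coupling and rearomatisation, and no stereocenter is created because the dienone is symmetric.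

**Step 9**
Reactants: 17 (5R,6S,7R)-5-{[tert-butyl(dimethyl)silyl]oxy}-1,2,3,3′,5′-pentamethoxy-6,7-dimethyl-5,6,7,8-tetrahydrospiro[benzo[7]annulene-9,1′-cyclohexa-2′,5′-dien]-4′-one
Product: 18 (5R,6S,7R)-5-hydroxy-1,2,3,3′,5′-pentamethoxy-6,7-dimethyl-5,6,7,8-tetrahydrospiro[benzo[7]annulene-9,1′-cyclohexa-2′,5′-dien]-4′-one (CNP0288561.1)
Conditions: HF·pyridine, pyridine/THF, 0 °C → rt
Reagents that add atoms: none
Why: Fluoride-mediated cleavage of the silyl ether under buffered conditions that should leave the dienone and the benzylic stereocenter untouched.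

**Compound list**

1 | propionyl chloride | CCC(=O)Cl | starting material
2 | acetaldehyde | CC=O | starting material
3 | methylketene | CC=C=O | intermediate
4 | (3S,4R)-3,4-dimethyloxetan-2-one (cis) | O1[C@H](C)[C@H](C)C1=O | intermediate
5 | 4-(benzyloxy)-3,5-dimethoxybenzaldehyde | COc1cc(C=O)cc(OC)c1OCc1ccccc1 | starting material
6 | [4-(benzyloxy)-3,5-dimethoxyphenyl]methanol | COc1cc(CO)cc(OC)c1OCc1ccccc1 | intermediate
7 | 2-(benzyloxy)-5-(chloromethyl)-1,3-dimethoxybenzene | COc1cc(CCl)cc(OC)c1OCc1ccccc1 | intermediate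
8 | 5-bromo-1,2,3-trimethoxybenzene | COc1cc(Br)cc(OC)c1OC | starting material
9 | [4-(benzyloxy)-3,5-dimethoxybenzyl]magnesium chloride | COc1cc(C[Mg]Cl)cc(OC)c1OCc1ccccc1 | intermediate
10 | chloromagnesium (2S,3R)-4-[4-(benzyloxy)-3,5-dimethoxyphenyl]-2,3-dimethylbutanoate | COc1cc(C[C@@H](C)[C@H](C)C(=O)O[Mg]Cl)cc(OC)c1OCc1ccccc1 | intermediate
11 | (3,4,5-trimethoxyphenyl)lithium | [Li]c1cc(OC)c(OC)c(OC)c1 | intermediate
12 | lithium chloromagnesium (2S,3R)-4-[4-(benzyloxy)-3,5-dimethoxyphenyl]-2,3-dimethyl-1-(3,4,5-trimethoxyphenyl)butane-1,1-diolate | COc1cc(C[C@@H](C)[C@H](C)C(O[Li])(O[Mg]Cl)c2cc(OC)c(OC)c(OC)c2)cc(OC)c1OCc1ccccc1 | intermediate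
13 | (2S,3R)-4-[4-(benzyloxy)-3,5-dimethoxyphenyl]-2,3-dimethyl-1-(3,4,5-trimethoxyphenyl)butan-1-one | COc1cc(C[C@@H](C)[C@H](C)C(=O)c2cc(OC)c(OC)c(OC)c2)cc(OC)c1OCc1ccccc1 | intermediate
14 | (1R,2S,3R)-4-[4-(benzyloxy)-3,5-dimethoxyphenyl]-2,3-dimethyl-1-(3,4,5-trimethoxyphenyl)butan-1-ol | COc1cc(C[C@@H](C)[C@H](C)[C@@H](O)c2cc(OC)c(OC)c(OC)c2)cc(OC)c1OCc1ccccc1 | intermediate
15 | {[(1R,2S,3R)-4-[4-(benzyloxy)-3,5-dimethoxyphenyl]-2,3-dimethyl-1-(3,4,5-trimethoxyphenyl)butyl]oxy}(tert-butyl)dimethylsilane | COc1cc(C[C@@H](C)[C@H](C)[C@@H](O[Si](C)(C)C(C)(C)C)c2cc(OC)c(OC)c(OC)c2)cc(OC)c1OCc1ccccc1 | intermediate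
16 | 4-[(2R,3S,4R)-4-{[tert-butyl(dimethyl)silyl]oxy}-2,3-dimethyl-4-(3,4,5-trimethoxyphenyl)butyl]-2,6-dimethoxyphenol | COc1cc(C[C@@H](C)[C@H](C)[C@@H](O[Si](C)(C)C(C)(C)C)c2cc(OC)c(OC)c(OC)c2)cc(OC)c1O | intermediate
17 | (5R,6S,7R)-5-{[tert-butyl(dimethyl)silyl]oxy}-1,2,3,3′,5′-pentamethoxy-6,7-dimethyl-5,6,7,8-tetrahydrospiro[benzo[7]annulene-9,1′-cyclohexa-2′,5′-dien]-4′-one | COC1=CC2(C=C(OC)C1=O)C[C@@H](C)[C@H](C)[C@@H](O[Si](C)(C)C(C)(C)C)c1cc(OC)c(OC)c(OC)c12 | intermediate
18 | (5R,6S,7R)-5-hydroxy-1,2,3,3′,5′-pentamethoxy-6,7-dimethyl-5,6,7,8-tetrahydrospiro[benzo[7]annulene-9,1′-cyclohexa-2′,5′-dien]-4′-one | COC1=CC2(C=C(OC)C1=O)C[C@@H](C)[C@H](C)[C@@H](O)c1cc(OC)c(OC)c(OC)c12 | target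

**Step count**

Total: 9 steps. Longest linear sequence: 8 steps (5 → 6 → 7 → 13 → 14 → 15 → 16 → 17 → 18, steps 2–9); step 1 is the one-step side branch to lactone 4.

**Steps most likely to fail**

Step 4. Three processes may go wrong. Wurtz-type homocoupling may compete while the benzylic Grignard reagent forms. The lactone may be opened by elimination or at the acyl carbon instead of by substitution at C7. The aryllithium may add sluggishly or twice to the magnesium carboxylate, with epimerisation at C6 during the quench. The fallback sets out from 4 and 7 and comes back at 13. Only the copper-catalysed opening is run and the mixture is acidified to isolate (2S,3R)-4-[4-(benzyloxy)-3,5-dimethoxyphenyl]-2,3-dimethylbutanoic acid F1. This is coupled with N,O-dimethylhydroxylamine hydrochloride (EDC·HCl, DMAP, CH2Cl2) to give (2S,3R)-4-[4-(benzyloxy)-3,5-dimethoxyphenyl]-N-methoxy-N,2,3-trimethylbutanamide F2. Aryllithium 11 is then added to F2 at −78 °C (Weinreb ketone synthesis), where the chelated tetrahedral intermediate prevents over-addition, to give 13.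

Step 8. The phenoxenium ion may be captured by the solvent or by a second molecule instead of closing the seven-membered ring, or the acid set free may promote rearrangement of the dienone. The fallback sets out from 16 and comes back at 17, and it separates oxidation from C–C bond formation. Phenol 16 is oxidised with PhI(OAc)2 in MeOH at 0 °C to the quinol ether 4-[(2R,3S,4R)-4-{[tert-butyl(dimethyl)silyl]oxy}-2,3-dimethyl-4-(3,4,5-trimethoxyphenyl)butyl]-2,4,6-trimethoxycyclohexa-2,5-dien-1-one F3. F3 is then ionised at its tertiary methoxy group with BF3·OEt2 in CH2Cl2 at −78 °C, so that ring A closes onto the dimethoxy-stabilised cation under oxidant-free, dilute conditions to give 17.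

Step 5. Facial selectivity may be poor because the catalyst has to override the Felkin–Anh bias of the α-methyl ketone, and the hindered ketone may react slowly with uncatalysed background reduction. The fallback sets out from 13 and comes back at 14, and it uses the substrate bias instead of fighting it. Reduction with LiBH(s-Bu)3 in THF at −78 °C should give the Felkin–Anh product (1S,2S,3R)-4-[4-(benzyloxy)-3,5-dimethoxyphenyl]-2,3-dimethyl-1-(3,4,5-trimethoxyphenyl)butan-1-ol F4. Mitsunobu inversion of F4 (4-nitrobenzoic acid, PPh3, DIAD, THF, 0 °C) gives (1R,2S,3R)-4-[4-(benzyloxy)-3,5-dimethoxyphenyl]-2,3-dimethyl-1-(3,4,5-trimethoxyphenyl)butyl 4-nitrobenzoate F5, and methanolysis (K2CO3, MeOH) gives 14.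

**Further compounds**

F1 | step 4 | (2S,3R)-4-[4-(benzyloxy)-3,5-dimethoxyphenyl]-2,3-dimethylbutanoic acid | COc1cc(C[C@@H](C)[C@H](C)C(=O)O)cc(OC)c1OCc1ccccc1
F2 | step 4 | (2S,3R)-4-[4-(benzyloxy)-3,5-dimethoxyphenyl]-N-methoxy-N,2,3-trimethylbutanamide | COc1cc(C[C@@H](C)[C@H](C)C(=O)N(C)OC)cc(OC)c1OCc1ccccc1
F3 | step 8 | 4-[(2R,3S,4R)-4-{[tert-butyl(dimethyl)silyl]oxy}-2,3-dimethyl-4-(3,4,5-trimethoxyphenyl)butyl]-2,4,6-trimethoxycyclohexa-2,5-dien-1-one | COC1=CC(OC)(C[C@@H](C)[C@H](C)[C@@H](O[Si](C)(C)C(C)(C)C)c2cc(OC)c(OC)c(OC)c2)C=C(OC)C1=O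
F4 | step 5 | (1S,2S,3R)-4-[4-(benzyloxy)-3,5-dimethoxyphenyl]-2,3-dimethyl-1-(3,4,5-trimethoxyphenyl)butan-1-ol | COc1cc(C[C@@H](C)[C@H](C)[C@H](O)c2cc(OC)c(OC)c(OC)c2)cc(OC)c1OCc1ccccc1
F5 | step 5 | (1R,2S,3R)-4-[4-(benzyloxy)-3,5-dimethoxyphenyl]-2,3-dimethyl-1-(3,4,5-trimethoxyphenyl)butyl 4-nitrobenzoate | COc1cc(C[C@@H](C)[C@H](C)[C@@H](OC(=O)c2ccc(cc2)[N+](=O)[O-])c2cc(OC)c(OC)c(OC)c2)cc(OC)c1OCc1ccccc1
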